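## Retrosynthetic overview

1. The target comes from its heptabenzyl ether by global hydrogenolysis. That ether is cut at C4–C4a of ring C, an intramolecular Friedel–Crafts acylation of an (S)-3-aryl-3-aryloxypropanoic acid. Ring C is the only ring built, and it is closed last.
2. Feature used: ring A bears oxygen at C5, C7 and C8a (O1) in a 1,3,5 pattern. With C4–C4a cut, it is a 3,5-bis(benzyloxy)phenyl group on the C2 oxygen. Its two CH carbons flanking the O1-bearing carbon are interchangeable and strongly activated, so whichever attacks becomes C4a and only the 5,7-pattern can arise.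
3. O1–C2 is cut next: invertive Mitsunobu etherification of the (R)-benzylic alcohol, which comes from Ru-catalysed asymmetric hydrogenation of the beta-keto ester. These two steps set C2 as (S).
4. The C5'–C6(flavone) bond is cut by Suzuki–Miyaura coupling of a ring B boronate (from 5-bromovanillin) with 6-iodo-tri-O-benzylapigenin (from apigenin, whose rings are bought intact).
5. Order of construction: rings A and B and the flavone rings arrive with the starting materials. The biaryl bond is made first, then the chain C2–C3–C4, then O1–C2, then ring C.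

Key step: step 13

Notation: Ar* = 3,4-bis(benzyloxy)-5-{5,7-bis(benzyloxy)-2-[4-(benzyloxy)phenyl]-4-oxo-4H-chromen-6-yl}phenyl, that is, benzylated ring B carrying the benzylated flavone at C5'. Plain and primed locants refer to the flavanone unit.

Assumption: the target defines only C2. The C5'–C6(flavone) axis (three ortho oxygens, one ortho hydrogen) is treated as configurationally unassigned, so benzylated intermediates may appear as rotamers that converge in the target.

## Route

Step 1
Reactants: 1 apigenin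
Product: 2 7-(benzyloxy)-2-[4-(benzyloxy)phenyl]-5-hydroxy-4H-chromen-4-one
Conditions: BnBr (2.2 equiv), K2CO3, DMF, rt
Reagents that add atoms: benzyl bromide, BrCc1ccccc1
Why: Williamson etherification, in which the free 7-OH and 4'-OH are alkylated while the 5-OH, held in a hydrogen bond to the C4 carbonyl, should stay untouched with two equivalents of halide and a mild carbonate base.

Step 2
Reactants: 2 7-(benzyloxy)-2-[4-(benzyloxy)phenyl]-5-hydroxy-4H-chromen-4-one
Product: 3 7-(benzyloxy)-2-[4-(benzyloxy)phenyl]-5-hydroxy-6-iodo-4H-chromen-4-one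
Conditions: BnMe3N·ICl2 (1.1 equiv), CaCO3, CH2Cl2/MeOH, rt, dark
Reagents that add atoms: benzyltrimethylammonium dichloroiodate, C[N+](C)(C)Cc1ccccc1.Cl[I-]Cl
Why: Electrophilic aromatic iodination, for which this reagent is known to attack 5,7-dioxygenated flavones with free 5-OH and alkylated 7-oxygen at C6 (ortho to the chelated phenol) rather than at C8, while CaCO3 takes up the HCl.

Step 3
Reactants: 3 7-(benzyloxy)-2-[4-(benzyloxy)phenyl]-5-hydroxy-6-iodo-4H-chromen-4-one
Product: 4 5,7-bis(benzyloxy)-2-[4-(benzyloxy)phenyl]-6-iodo-4H-chromen-4-one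
Conditions: BnBr (1.5 equiv), K2CO3, DMF, 70 °C
Reagents that add atoms: benzyl bromide, BrCc1ccccc1
Why: Williamson etherification under more forcing conditions breaks the chelate and caps the last phenol, which would otherwise compete in the Mitsunobu step and bind SnCl4 in the key step.

Step 4
Reactants: 5 5-bromovanillin
Product: 6 3-bromo-4,5-dihydroxybenzaldehyde
Conditions: AlCl3, pyridine, CH2Cl2, reflux; then 2 M HCl
Reagents that add atoms: none
Why: Lewis acid ether cleavage of an ortho-hydroxyanisole, in which aluminium held by the phenolate and the neighbouring methoxy oxygen activates the O–CH3 bond for attack by pyridine, while aldehyde and aryl bromide are inert.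

Step 5
Reactants: 6 3-bromo-4,5-dihydroxybenzaldehyde
Product: 7 3,4-bis(benzyloxy)-5-bromobenzaldehyde
Conditions: BnBr (2.5 equiv), K2CO3, DMF, 60 °C
Reagents that add atoms: benzyl bromide, BrCc1ccccc1
Why: Williamson etherification of both catechol oxygens gives ring B in the same protecting group as the rest of the molecule, so that one final operation frees all phenols.

Step 6
Reactants: 7 3,4-bis(benzyloxy)-5-bromobenzaldehyde
Product: 8 3,4-bis(benzyloxy)-5-(4,4,5,5-tetramethyl-1,3,2-dioxaborolan-2-yl)benzaldehyde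
Conditions: B2pin2, PdCl2(dppf), KOAc, 1,4-dioxane, 90 °C
Reagents that add atoms: bis(pinacolato)diboron, CC1(C)OB(OC1(C)C)B1OC(C)(C)C(C)(C)O1
Why: Miyaura borylation, which tolerates the aldehyde and, with acetate as a weak base, should stop at the boronate without homocoupling.

Step 7
Reactants: 4 5,7-bis(benzyloxy)-2-[4-(benzyloxy)phenyl]-6-iodo-4H-chromen-4-one; 8 3,4-bis(benzyloxy)-5-(4,4,5,5-tetramethyl-1,3,2-dioxaborolan-2-yl)benzaldehyde
Product: 9 Ar*-CHO, 3,4-bis(benzyloxy)-5-{5,7-bis(benzyloxy)-2-[4-(benzyloxy)phenyl]-4-oxo-4H-chromen-6-yl}benzaldehyde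
Conditions: Pd(OAc)2, SPhos, K3PO4, toluene/H2O, 90 °C
Reagents that add atoms: none
Why: Suzuki–Miyaura coupling, in which the aryl iodide adds readily to zerovalent palladium, the bulky electron-rich SPhos ligand suits biaryls with three ortho substituents, and boron sits on ring B because a flavone boronate flanked by two alkoxy groups would protodeboronate.

Step 8
Reactants: 9 Ar*-CHO
Product: 10 Ar*-CO2H, the corresponding benzoic acid
Conditions: NaClO2, NaH2PO4, 2-methyl-2-butene (large excess), THF/t-BuOH/H2O, 0 °C to rt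
Reagents that add atoms: sodium chlorite, [Na+].[O-]Cl=O
Why: Pinnick oxidation converts the aldehyde selectively at buffered pH, and the alkene scavenger traps hypochlorous acid before it can chlorinate the electron-rich rings.

Step 9
Reactants: 10 Ar*-CO2H
Product: 13 ethyl 3-oxo-3-Ar*-propanoate (beta-keto ester), via acyl imidazolide 11 (not isolated), via acylmalonic half ester 12 (not isolated)
Conditions: CDI, THF, rt; then KO2CCH2CO2Et, MgCl2, Et3N, MeCN/THF, rt to 40 °C; 1 M HCl work-up
Reagents that add atoms: 1,1'-carbonyldiimidazole, O=C(n1ccnc1)n1ccnc1 (imidazolyl group of 11 only); potassium ethyl malonate, CCOC(=O)CC(=O)[O-].[K+]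
Why: Masamune–Brooks C-acylation (a decarboxylative Claisen condensation), in which the magnesium-chelated enolate of the malonate half ester attacks the acyl imidazolide and the adduct loses CO2, so the beta-keto ester forms under nearly neutral conditions that spare the flavone and the benzyl ethers.

Step 10
Reactants: 13 ethyl 3-oxo-3-Ar*-propanoate
Product: 14 ethyl (3R)-3-hydroxy-3-Ar*-propanoate
Conditions: [RuCl(p-cymene)((S)-SEGPHOS)]Cl (2 mol %), H2 (50 bar), EtOH/CH2Cl2, 50 °C
Reagents that add atoms: none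
Why: Noyori-type asymmetric hydrogenation, in which the keto ester binds divalent ruthenium through both carbonyl oxygens and the (S)-configured biaryl diphosphine shields one ketone face, the known sense for 3-aryl-3-oxopropanoates being (S)-ligand to (R)-alcohol, while aryl benzyl ethers and the pyranone C=C bond of the flavone are not substrates for this catalyst.

Step 11
Reactants: 14 ethyl (3R)-3-hydroxy-3-Ar*-propanoate; 15 3,5-bis(benzyloxy)phenol
Product: 16 ethyl (3S)-3-[3,5-bis(benzyloxy)phenoxy]-3-Ar*-propanoate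
Conditions: PPh3, DIAD, toluene, 0 °C to rt
Reagents that add atoms: none
Why: Mitsunobu etherification, in which the phenoxide displaces the oxyphosphonium group at the benzylic carbon by SN2 with inversion, turning the (R)-carbinol into the (S)-ether carbon that is C2 of the target, while the non-polar solvent and low temperature disfavour ionisation and elimination.

Step 12
Reactants: 16 ethyl (3S)-3-[3,5-bis(benzyloxy)phenoxy]-3-Ar*-propanoate
Product: 17 (3S)-3-[3,5-bis(benzyloxy)phenoxy]-3-Ar*-propanoic acid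
Conditions: LiOH, THF/H2O, 0 °C to rt; then cold 1 M HCl to pH 3–4
Reagents that add atoms: lithium hydroxide, [Li+].[OH-]
Why: Ester saponification by addition–elimination at the acyl carbon, in which hydroxide should attack the unhindered ethyl ester faster than it removes a proton next to it, the carboxylate formed no longer expels aryloxide, and the stereocentre is not a reacting atom.

Step 13
Reactants: 17 (3S)-3-[3,5-bis(benzyloxy)phenoxy]-3-Ar*-propanoic acid
Product: 19 (2S)-5,7-bis(benzyloxy)-2-Ar*-chroman-4-one (heptabenzyl ether of the target), via acid chloride 18 (not isolated)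
Conditions: 1-chloro-N,N,2-trimethylprop-1-en-1-amine (1.2 equiv), CH2Cl2, 0 °C; then 2,6-di-tert-butyl-4-methylpyridine (1.5 equiv), SnCl4 (3.5 equiv, to cover the flavone carbonyl and the amide by-product as well), −78 to −40 °C; cold aq NaHCO3 quench
Reagents that add atoms: 1-chloro-N,N,2-trimethylprop-1-en-1-amine, CC(C)=C(Cl)N(C)C (its chlorine stands in 18 only and is lost again on the way to 19)
Why: The alpha-chloroenamine makes acid chloride 18 without releasing acid, SnCl4 polarises the acyl chloride, a ring A carbon next to the O1-bearing carbon (para to one benzyloxy group, ortho to the other) attacks the acyl carbon, and the arenium ion gives its proton to the hindered pyridine, which forms C4–C4a. The closest known reaction is the intramolecular Friedel–Crafts acylation of 3-aryloxypropanoic acids to chroman-4-ones, which is also known for 3-aryl-3-(3,5-dialkoxyphenoxy)propanoic acids as a way to flavanones. Ring C (O1–C2–C3–C4–C4a–C8a) closes in a 6-exo-trig mode at the acyl carbon, the C=O bond staying outside the new ring. No stereocentre is created, and C2, set in steps 10 and 11, is not a reacting atom and stays (S) as long as the C2–O1 bond remains intact. Site selectivity is built in, because the two reactive ring A carbons interchange by rotation about the O1–aryl bond, the third activated carbon (para to O1) cannot reach the acyl group, and the alternative five-membered closure onto C2' or C6' of ring B (an indanone) involves a far less nucleophilic ring. The selectivity that must be won is acylation over Lewis acid ionisation of the benzylic C2–O1 bond, and it is served by the trioxygenated ring A, the low temperature, a pyridine that removes HCl but is too hindered to bind tin or enolise the product, the 4'-benzyloxy group being twisted out of conjugation between its two ortho neighbours, and the tin-bound flavone carbonyl making the C5' substituent electron-withdrawing.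

Step 14
Reactants: 19 (2S)-5,7-bis(benzyloxy)-2-Ar*-chroman-4-one
Product: 20 target, (2S)-2-{3,4-dihydroxy-5-[5,7-dihydroxy-2-(4-hydroxyphenyl)-4-oxo-4H-chromen-6-yl]phenyl}-5,7-dihydroxychroman-4-one
Conditions: H2 (1 atm), Pd(OH)2/C, THF/MeOH, rt, stopped after uptake of seven equivalents
Reagents that add atoms: none
Why: Catalytic hydrogenolysis cleaves the seven aryl benzyl ethers faster than it touches the pyranone C=C bond, the chelated aryl ketone or the cyclic C2–O1 bond, and the neutral medium avoids the base-induced ring opening that would racemise C2.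

## Compound list

1 | apigenin | O=c1cc(-c2ccc(O)cc2)oc2cc(O)cc(O)c12 | starting material
2 | 7-(benzyloxy)-2-[4-(benzyloxy)phenyl]-5-hydroxy-4H-chromen-4-one | O=c1cc(-c2ccc(OCc3ccccc3)cc2)oc2cc(OCc3ccccc3)cc(O)c12 | intermediate
3 | 7-(benzyloxy)-2-[4-(benzyloxy)phenyl]-5-hydroxy-6-iodo-4H-chromen-4-one | O=c1cc(-c2ccc(OCc3ccccc3)cc2)oc2cc(OCc3ccccc3)c(I)c(O)c12 | intermediate
4 | 5,7-bis(benzyloxy)-2-[4-(benzyloxy)phenyl]-6-iodo-4H-chromen-4-one | O=c1cc(-c2ccc(OCc3ccccc3)cc2)oc2cc(OCc3ccccc3)c(I)c(OCc3ccccc3)c12 | intermediate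
5 | 5-bromovanillin | COc1cc(C=O)cc(Br)c1O | starting material
6 | 3-bromo-4,5-dihydroxybenzaldehyde | O=Cc1cc(O)c(O)c(Br)c1 | intermediate
7 | 3,4-bis(benzyloxy)-5-bromobenzaldehyde | O=Cc1cc(OCc2ccccc2)c(OCc2ccccc2)c(Br)c1 | intermediate
8 | 3,4-bis(benzyloxy)-5-(4,4,5,5-tetramethyl-1,3,2-dioxaborolan-2-yl)benzaldehyde | O=Cc1cc(OCc2ccccc2)c(OCc2ccccc2)c(B2OC(C)(C)C(C)(C)O2)c1 | intermediate
9 | Ar*-CHO, biaryl aldehyde | O=Cc1cc(OCc2ccccc2)c(OCc2ccccc2)c(-c2c(OCc3ccccc3)cc3oc(-c4ccc(OCc5ccccc5)cc4)cc(=O)c3c2OCc2ccccc2)c1 | intermediate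
10 | Ar*-CO2H, biaryl carboxylic acid | OC(=O)c1cc(OCc2ccccc2)c(OCc2ccccc2)c(-c2c(OCc3ccccc3)cc3oc(-c4ccc(OCc5ccccc5)cc4)cc(=O)c3c2OCc2ccccc2)c1 | intermediate
11 | Ar*-C(O)-imidazol-1-yl, acyl imidazolide (not isolated) | O=C(n1ccnc1)c1cc(OCc2ccccc2)c(OCc2ccccc2)c(-c2c(OCc3ccccc3)cc3oc(-c4ccc(OCc5ccccc5)cc4)cc(=O)c3c2OCc2ccccc2)c1 | intermediate
12 | 2-(ethoxycarbonyl)-3-oxo-3-Ar*-propanoic acid, acylmalonic half ester (not isolated; its CH centre is configurationally labile and undefined) | CCOC(=O)C(C(=O)O)C(=O)c1cc(OCc2ccccc2)c(OCc2ccccc2)c(-c2c(OCc3ccccc3)cc3oc(-c4ccc(OCc5ccccc5)cc4)cc(=O)c3c2OCc2ccccc2)c1 | intermediate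
13 | ethyl 3-oxo-3-Ar*-propanoate | CCOC(=O)CC(=O)c1cc(OCc2ccccc2)c(OCc2ccccc2)c(-c2c(OCc3ccccc3)cc3oc(-c4ccc(OCc5ccccc5)cc4)cc(=O)c3c2OCc2ccccc2)c1 | intermediate
14 | ethyl (3R)-3-hydroxy-3-Ar*-propanoate | CCOC(=O)C[C@@H](O)c1cc(OCc2ccccc2)c(OCc2ccccc2)c(-c2c(OCc3ccccc3)cc3oc(-c4ccc(OCc5ccccc5)cc4)cc(=O)c3c2OCc2ccccc2)c1 | intermediate
15 | 3,5-bis(benzyloxy)phenol | Oc1cc(OCc2ccccc2)cc(OCc2ccccc2)c1 | starting material
16 | ethyl (3S)-3-[3,5-bis(benzyloxy)phenoxy]-3-Ar*-propanoate | CCOC(=O)C[C@@H](c1cc(OCc2ccccc2)c(OCc2ccccc2)c(-c2c(OCc3ccccc3)cc3oc(-c4ccc(OCc5ccccc5)cc4)cc(=O)c3c2OCc2ccccc2)c1)Oc1cc(OCc2ccccc2)cc(OCc2ccccc2)c1 | intermediate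
17 | (3S)-3-[3,5-bis(benzyloxy)phenoxy]-3-Ar*-propanoic acid | OC(=O)C[C@@H](c1cc(OCc2ccccc2)c(OCc2ccccc2)c(-c2c(OCc3ccccc3)cc3oc(-c4ccc(OCc5ccccc5)cc4)cc(=O)c3c2OCc2ccccc2)c1)Oc1cc(OCc2ccccc2)cc(OCc2ccccc2)c1 | intermediate
18 | (3S)-3-[3,5-bis(benzyloxy)phenoxy]-3-Ar*-propanoyl chloride (not isolated) | ClC(=O)C[C@@H](c1cc(OCc2ccccc2)c(OCc2ccccc2)c(-c2c(OCc3ccccc3)cc3oc(-c4ccc(OCc5ccccc5)cc4)cc(=O)c3c2OCc2ccccc2)c1)Oc1cc(OCc2ccccc2)cc(OCc2ccccc2)c1 | intermediate
19 | (2S)-5,7-bis(benzyloxy)-2-Ar*-chroman-4-one, heptabenzyl ether of the target | O=C1C[C@@H](c2cc(OCc3ccccc3)c(OCc3ccccc3)c(-c3c(OCc4ccccc4)cc4oc(-c5ccc(OCc6ccccc6)cc5)cc(=O)c4c3OCc3ccccc3)c2)Oc2cc(OCc3ccccc3)cc(OCc3ccccc3)c21 | intermediate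
20 | CNP0176432.1, (2S)-flavanone–flavone dimer | O=C1C[C@@H](c2cc(O)c(O)c(-c3c(O)cc4oc(-c5ccc(O)cc5)cc(=O)c4c3O)c2)Oc2cc(O)cc(O)c21 | target

## Step count and weak points

Total step count: 14.
Longest linear sequence: 11 (steps 4 to 14, from 5-bromovanillin).

**Step 13 (key step).**
- What may go wrong: the Lewis acid may break the benzylic C2–O1 bond before or after acylation, which means loss of the ring A phenol, or ring opening and reclosure with erosion of configuration. Benzyl groups next to the two carbonyls may also be lost through chelation, with benzyl transfer to ring A.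
- Fallback: ring C is closed at O1–C2 instead, setting out from 9.
- Commercial 2,4,6-trihydroxyacetophenone is dibenzylated (BnBr, K2CO3, acetone) to 1-[2,4-bis(benzyloxy)-6-hydroxyphenyl]ethanone F1.
- Claisen–Schmidt condensation of this ketone with 9 (KOH, EtOH/THF, rt) should give the (E)-2'-hydroxychalcone F2.
- NaOAc in refluxing EtOH closes it by oxa-Michael addition to the racemic heptabenzyl flavanone F3.
- Kinetic resolution follows by asymmetric transfer hydrogenation (RuCl(p-cymene)[(R,R)-TsDPEN], HCO2H/Et3N, EtOAc, stopped near half conversion). It is expected to reduce the (2R)-ketone to the cis-(2R,4R)-flavan-4-ol F4 and to leave the (2S)-ketone, which is separated by chromatography.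
- The route is rejoined at 19.

**Step 11.**
- What may go wrong: the activated alcohol may lose a proton from the acidic methylene next to the ester (dehydration towards the cinnamate) instead of being displaced. Partial ionisation at the electron-rich benzylic carbon may also erode the inversion.
- Fallback: the carboxyl carbon is masked as a terminal alkene, so that no acidic C–H flanks the carbinol. It sets out from 9.
- Asymmetric allylboration with (+)-Ipc2B(allyl) (from (−)-alpha-pinene; Et2O, −78 °C, ethanolamine work-up) is expected to give the (R)-homoallylic alcohol (1R)-1-Ar*-but-3-en-1-ol F5.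
- Mitsunobu etherification with 15 (PPh3, DIAD, toluene, 0 °C) inverts it to the (S)-aryl ether F6.
- Lemieux–Johnson cleavage (OsO4 cat., NaIO4, 2,6-lutidine, dioxane/H2O) gives the (3S)-3-aryloxy-3-Ar*-propanal F7.
- This aldehyde is taken crude into a Pinnick oxidation, and the route is rejoined at 17.

**Step 7.**
- What may go wrong: transmetalation may be slow at a palladium centre flanked by two benzyloxy groups, so that protodeboronation of the boronate and hydrodeiodination of the flavone overtake coupling.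
- Fallback: a base-free, copper-assisted Stille coupling, setting out from 7.
- Stannylation ((Me3Sn)2, Pd(PPh3)4, toluene, 100 °C) gives 3,4-bis(benzyloxy)-5-(trimethylstannyl)benzaldehyde F8.
- This stannane is coupled with 4 (Pd(PPh3)4, CuI, CsF, DMF, 50 °C), and the route is rejoined at 9.

## Further compounds

F1 | step 13 | 1-[2,4-bis(benzyloxy)-6-hydroxyphenyl]ethanone | CC(=O)c1c(O)cc(OCc2ccccc2)cc1OCc1ccccc1
F2 | step 13 | (E)-1-[2,4-bis(benzyloxy)-6-hydroxyphenyl]-3-Ar*-prop-2-en-1-one | O=C(/C=C/c1cc(OCc2ccccc2)c(OCc2ccccc2)c(-c2c(OCc3ccccc3)cc3oc(-c4ccc(OCc5ccccc5)cc4)cc(=O)c3c2OCc2ccccc2)c1)c1c(O)cc(OCc2ccccc2)cc1OCc1ccccc1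
F3 | step 13 | racemic 5,7-bis(benzyloxy)-2-Ar*-chroman-4-one | O=C1CC(c2cc(OCc3ccccc3)c(OCc3ccccc3)c(-c3c(OCc4ccccc4)cc4oc(-c5ccc(OCc6ccccc6)cc5)cc(=O)c4c3OCc3ccccc3)c2)Oc2cc(OCc3ccccc3)cc(OCc3ccccc3)c21
F4 | step 13 | (2R,4R)-5,7-bis(benzyloxy)-2-Ar*-chroman-4-ol (cis) | O[C@@H]1C[C@H](c2cc(OCc3ccccc3)c(OCc3ccccc3)c(-c3c(OCc4ccccc4)cc4oc(-c5ccc(OCc6ccccc6)cc5)cc(=O)c4c3OCc3ccccc3)c2)Oc2cc(OCc3ccccc3)cc(OCc3ccccc3)c21
F5 | step 11 | (1R)-1-Ar*-but-3-en-1-ol | C=CC[C@@H](O)c1cc(OCc2ccccc2)c(OCc2ccccc2)c(-c2c(OCc3ccccc3)cc3oc(-c4ccc(OCc5ccccc5)cc4)cc(=O)c3c2OCc2ccccc2)c1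
F6 | step 11 | (1S)-1-Ar*-but-3-en-1-yl 3,5-bis(benzyloxy)phenyl ether | C=CC[C@@H](c1cc(OCc2ccccc2)c(OCc2ccccc2)c(-c2c(OCc3ccccc3)cc3oc(-c4ccc(OCc5ccccc5)cc4)cc(=O)c3c2OCc2ccccc2)c1)Oc1cc(OCc2ccccc2)cc(OCc2ccccc2)c1
F7 | step 11 | (3S)-3-[3,5-bis(benzyloxy)phenoxy]-3-Ar*-propanal | O=CC[C@@H](c1cc(OCc2ccccc2)c(OCc2ccccc2)c(-c2c(OCc3ccccc3)cc3oc(-c4ccc(OCc5ccccc5)cc4)cc(=O)c3c2OCc2ccccc2)c1)Oc1cc(OCc2ccccc2)cc(OCc2ccccc2)c1
F8 | step 7 | 3,4-bis(benzyloxy)-5-(trimethylstannyl)benzaldehyde | O=Cc1cc(OCc2ccccc2)c(OCc2ccccc2)c([Sn](C)(C)C)c1
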